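**Assumptions (one line each)**
- The exocyclic bromoalkene is taken exactly as drawn in the target SMILES (bromine cis to ring C4). Step 6 gives an E/Z mixture, and the drawn isomer is isolated from it.
- Pent-4-ynal is volatile and unstable, so it is made fresh from commercial 4-pentyn-1-ol. Catalysts and bulk reagents are not numbered.

## Retrosynthetic overview
1. Acetoxyfimbrolide comes from its TBS ether by Si→Ac exchange. The silyl ether keeps the carbinol inert during the later bromination and base steps.
2. The 4-bromo-5-(bromomethylene)butenolide comes from a γ-(bromomethylene)butyrolactone by a new NBS bromination / vinylogous dehydrobromination cascade. This forms the C3=C4 bond, the C4–Br and the exocyclic CHBr.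
3. That lactone is formed (ring closure) by 5-exo-dig bromolactonization of a 2-substituted pent-4-ynoic acid, which comes from a Pinnick oxidation of the TBS-protected aldol.
4. The carbinol stereocentre is set by a D-proline-catalysed cross-aldol of pent-4-ynal with butanal. The C2 epimers do not matter because C3 ends up sp².

## Route

**Step 1**
Reactants: 1 (4-pentyn-1-ol)
Product: 2 (pent-4-ynal)
Conditions: Dess–Martin periodinane, NaHCO3, CH2Cl2, 0 °C → rt
Reagents that add atoms: none
Why: Mild oxidation of a primary alcohol to the aldehyde, which leaves the terminal alkyne untouched. The product is used at once as a solution.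

**Step 2**
Reactants: 2 (pent-4-ynal, donor, added by syringe pump over 12 h); 3 (butanal, acceptor, 3 equiv)
Product: 4 ((3R)-3-hydroxy-2-(prop-2-yn-1-yl)hexanal, C2-epimeric mixture, anti major)
Conditions: D-proline (20 mol%), DMF, 4 °C, 24 h
Reagents that add atoms: none
Why: Proline-catalysed direct cross-aldol (enamine catalysis, Houk–List type transition state). D-proline gives the mirror-image face selectivity of L-proline, which gives 3S for this substituent pattern, so the carbinol is R. Slow addition of the donor suppresses its self-aldol.

**Step 3**
Reactants: 4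
Product: 5 ((3R)-3-(tert-butyldimethylsilyloxy)-2-(prop-2-yn-1-yl)hexanal)
Conditions: TBSCl, imidazole, DMF, 0 °C → rt
Reagents that add atoms: TBSCl, CC(C)(C)[Si](C)(C)Cl
Why: Silylation of the secondary alcohol, which is untouched stereochemically. It prevents later bicyclic-ketal formation and β-acetoxy elimination, and it cannot be lost as a leaving group in the base step.

**Step 4**
Reactants: 5
Product: 6 ((3R)-3-(TBSO)-2-(prop-2-yn-1-yl)hexanoic acid)
Conditions: NaClO2, NaH2PO4, 2-methyl-2-butene, t-BuOH/H2O, rt
Reagents that add atoms: sodium chlorite (supplies O), [Na+].[O-]Cl=O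
Why: Pinnick oxidation converts the aldehyde to the acid. The alkene scavenger removes HOCl so the alkyne survives, and the carbinol is not involved.

**Step 5**
Reactants: 6
Product: 7 ((5-bromomethylene)-3-[(1R)-1-(TBSO)butyl]dihydrofuran-2-one, C3 epimers; exocyclic alkene geometry irrelevant because it is destroyed in Step 6)
Conditions: NBS (1.1 equiv), NaHCO3 (2 equiv), MeCN, 0 °C → rt, dark
Reagents that add atoms: NBS, O=C1CCC(=O)N1Br
Why: Electrophilic 5-exo-dig bromolactonization of the alkynoic acid by anti addition of carboxylate and Br+. Silver is avoided because it would make the 1-bromoalkyne.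

**Step 6**
Reactants: 7
Product: 8 (3-[(1R)-1-(TBSO)butyl]-4-bromo-5-(bromomethylene)furan-2(5H)-one, Br cis to C4 as drawn)
Conditions: NBS (2.6 equiv), MeCN, 50 °C, dark, 8 h; then Et3N (4 equiv), 0 °C, 20 min; chromatographic separation of the E/Z isomers
Reagents that add atoms: NBS, O=C1CCC(=O)N1Br (Et3N is lost as its HBr salt)
Why: Proposed new method: the first Br+ attacks the nucleophilic exocyclic carbon of the enol lactone, and loss of H-4 gives the endocyclic 5-(dibromomethyl)furan-2(3H)-one. The second Br+ adds at C4 (the enol-ether β-carbon), and loss of H-4 gives the 4-bromo-5-(dibromomethyl)furan-2(3H)-one. Et3N then removes the acidic C3–H to give an aromatic 2-oxidofuran, which expels Br⁻ from CHBr2 in a vinylogous E1cB (1,6) elimination. This installs C3=C4, keeps C4–Br and forms the exocyclic =CHBr. The closest known reactions are NBS halogenation of enol lactones and the base-induced 1,6-elimination of 5-(bromomethyl)-2(3H)-furanones to 5-methylene-2(5H)-furanones. NBS releases succinimide rather than HBr, so the TBS ether survives. The silyloxy group is a poor leaving group in the E1cB step. The carbinol carbon is never ionised.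

**Step 7**
Reactants: 8
Product: 9 (acetoxyfimbrolide, (R)-configured)
Conditions: Ac2O (5 equiv), Bi(OTf)3 (3 mol%), MeCN, 0 °C → rt
Reagents that add atoms: Ac2O, CC(=O)OC(C)=O
Why: Lewis-acid-catalysed silyl ether → acetate exchange. The O–Si bond is cleaved and the C–O bond is not, so configuration is retained. The allylic C–O bond is deactivated toward ionisation by the electron-poor butenolide.

## Compound list
1 | 4-pentyn-1-ol | C#CCCCO | starting material
2 | pent-4-ynal | C#CCCC=O | intermediate
3 | butanal | CCCC=O | starting material
4 | (3R)-3-hydroxy-2-(prop-2-yn-1-yl)hexanal | CCC[C@@H](O)C(CC#C)C=O | intermediate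
5 | (3R)-3-(TBSO)-2-(prop-2-yn-1-yl)hexanal | CCC[C@@H](O[Si](C)(C)C(C)(C)C)C(CC#C)C=O | intermediate
6 | (3R)-3-(TBSO)-2-(prop-2-yn-1-yl)hexanoic acid | CCC[C@@H](O[Si](C)(C)C(C)(C)C)C(CC#C)C(=O)O | intermediate
7 | 5-(bromomethylene)-3-[(1R)-1-(TBSO)butyl]dihydrofuran-2-one | CCC[C@@H](O[Si](C)(C)C(C)(C)C)C1CC(=CBr)OC1=O | intermediate
8 | 4-bromo-5-(bromomethylene)-3-[(1R)-1-(TBSO)butyl]furan-2(5H)-one | CCC[C@@H](O[Si](C)(C)C(C)(C)C)C1=C(Br)/C(=C\Br)OC1=O | intermediate
9 | acetoxyfimbrolide | CCC[C@@H](OC(C)=O)C1=C(Br)/C(=C\Br)OC1=O | target

**Total steps:** 7. **Longest linear sequence:** 7 (steps 1–7, from 4-pentyn-1-ol).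

## Three steps most likely to fail
1. **Step 6 (proposed new method).** The second bromination at C4 may compete with bromination at C3 or C5 through the dienol. The exocyclic alkene may also form mainly as the isomer with Br cis to ring O rather than the drawn one.
2. **Step 2 (cross-aldol).** Butanal is enolizable, so self-aldol and poor cross-selectivity are possible.
   Fallback: an Evans syn-aldol of N-(pent-4-ynoyl)oxazolidinone with butanal, with the auxiliary enantiomer chosen to give (3R). Then remove the auxiliary (LiOH/H2O2) and silylate, which gives 6 directly.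
3. **Step 7 (direct Si→Ac exchange).** The Lewis acid may decompose the bromobutenolide or give incomplete exchange.
   Fallback: remove the TBS group with HF·pyridine (THF/pyridine, 0 °C), then acetylate with Ac2O/pyridine. DMAP is avoided because of possible attack at C4.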